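All runs are simulated with made-up constants; the scatter is artificial.

- Late in the spring run, which is the asked flask followed so far, target still climbs, from 27.8% at 50.0 min to 30.3% at 150 min. That rise of 2.5 percentage points stands against a scatter of 1 point per reading, so it is thin evidence, but I build on it.

all flasks: solid substrate 0.10 M
- spring: first nucleophile 0.18 M; second nucleophile 0.11 M; temperature 70 °C; the very flask that is asked about, followed so far
- winter: first nucleophile 0.18 M; second nucleophile 0.22 M; temperature 55 °C; run made earlier
- flask: first nucleophile 0.180 M; second nucleophile 0.110 M; temperature 70 °C; time 4.0 h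

| run | time / min | target / % | solid substrate / % |
|---|---|---|---|
| spring | 20.0 | 13.6 | 31.5 |
| spring | 50.0 | 27.8 | 0 |
| spring | 90.0 | 28.9 | 0.4 |
| spring | 150 | 30.3 | 0.2 |
| winter | 6.00 | 0.6 | 74.9 |
| winter | 12.0 | 1.5 | 64.6 |
| winter | 30.0 | 3.6 | 49.7 |
| winter | 80.0 | 11.0 | 7.0 |

(readings scatter by 1 percentage point)

- Monday's: at 4.0 h raise the temperature by 20 K, then wait 8.0 h
- Saturday's: change nothing and wait 8.0 h more
- Thursday's: at 4.0 h add first nucleophile, 100% of the amount charged, then wait 8.0 h
- Sunday's: at 4.0 h take out 90% of the target then present, then wait 8.0 h

- solid, in amounts per volume of the solution: solid substrate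
- target taken out counts as made
- at the start none of the solid substrate is in solution
- additions bring no volume worth counting

1. target, in percent of the solid substrate first charged, at 4.0 h
2. the option that brings most further target ("none" if no option brings more than 2 percentage points) (Monday's / Saturday's / Thursday's / Sunday's / none)
3. target present, with what was taken out counted in, in percent of the solid substrate first charged, after Monday's
4. target present, with what was taken out counted in, in percent of the solid substrate first charged, after Thursday's

- At the start of the flask, target reaches 13.6% by 20.0 min while the solid substrate falls to 31.5%. That is 19.9% of what the solid has lost.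
- From there to 50.0 min, the solid falls to 0% and target gains 14 points, which gives 45.1%.
- I call this φ: target gained per point of solid lost on that stretch, read as the chance that one molecule leaves its fork as target, the selectivity.
- φ is higher than the early figure, so I take it that part of the material is parked before the fork.
- The curve then has a knee at 50.0 min, and its final level is φ of the charge, 45.1%.
- At 150 min the gap to that level is 15 points. Gap divided by late slope gives a release time τ of 9.85 h.
- Closing the gap exponentially, I expect 32.4% at 4.0 h.
- Saturday's then adds 7.1 points. I book Sunday's the same. Target falls in no spring reading.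
- Thursday's roughly doubles first nucleophile. If that halves the odds against target, φ becomes 62.1%, and I get 42.1%.
- The winter run's early target rate is 5.67 times slower, though it also differs in second nucleophile. So I expect a rise of 20 K to reach the full level, 45.1%, in 8.0 h, above Thursday's. I commit to Monday's.
- The forecast says 31% now, none as best, 32.5% after Monday's and 32% after Thursday's: “Heat or extra first nucleophile could finish that residue”.
- The flask gives 32.7%, and the best option is Monday's, at 14 points, reaching 46.5%. Thursday's reaches 41.6%, and Saturday's brings 6.3 points.

    starting material → intermediate (k = 0.00138 s⁻¹, Ea = 93.0 kJ mol⁻¹)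
    first nucleophile + intermediate → target (k = 0.652 M⁻¹ s⁻¹, Ea = 73.0 kJ mol⁻¹)
    second nucleophile + intermediate → other capture product (k = 0.726 M⁻¹ s⁻¹, Ea = 37.0 kJ mol⁻¹)
    intermediate → solvolysis product (k = 0.0472 s⁻¹, Ea = 90.0 kJ mol⁻¹)
    starting material ⇌ dormant form (K = 27.0, k = 9.18 × 10⁻⁴ s⁻¹, Ea = 93.0 kJ mol⁻¹, ΔH = 17.0 kJ mol⁻¹)
    solid substrate ⇌ starting material, rate k6*(cs6 - [starting material]) while solid is left; crystals form when [starting material] > cs6 (solubility = 31.0 mM, k = 0.00431 s⁻¹)
    (constants at 70 °C)

- At 240 min the parked material is the dormant form, a resting state, at 30.4%. In the neighbour flask, second nucleophile is 0.066 M. With k₃ and k₂ the rate constants of capture by second and first nucleophile, the odds against target fall by k₃Δ[second nucleophile]/(k₂[first nucleophile]), which is 0.272. So φ becomes 51.4%. Its dormant form also stands at 30.4%, so I keep the part past the fork in the flask, target, other capture product and solvolysis product together, 69.1%, and reckon 35.5% of target. The neighbour flask gives 37.3%.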